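**Strategy**

Everything rests on opening ring B at the C6–C7 bond. C6, the spiro carbon, is the α-carbon of a ring-A ketone at C1 (the later methylidene carbon), and C7 is the end of the allyl unit C7–C8–C9 of ring B. The key step is an acid-triggered enol/allyl-cation spirocyclization: in one operation it closes ring B, builds the quaternary C6 stereocentre next to C5 and converges four diastereomers (epimers at C6 and at carbinol C9) onto one spiro enone. Its precursor is a monocyclic (4R)-bromo-dimethylcyclohexanone whose α-carbon carries a 2-chloro-3-hydroxy-3-methylpent-4-enyl chain. Markovnikov HBr addition and methylenation then complete the target.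

Key step: step 11

Numbering (spiro[5.5]undecane locants, also used for the carbons that become them): ring A = C1 (C=CH2), C2, C3, C4 (CHBr), C5 (CMe2), C6 (spiro); ring B = C6, C7, C8, C9 (C(CH3)Br), C10 (CHCl), C11. In this numbering the target reads 4R,6S,9R,10R.

Remark: centres that are destroyed later (the ester-bearing ring carbon in 6 and 8–13, the ring α-carbon in 14, the carbinol carbon in 10 and 12–14) are carried as epimer mixtures and are left open in the SMILES.

**Route**

Step 1
Reactants: 1 3-methylbut-2-en-1-ol
Product: 2 (2R)-2-bromo-3-chloro-3-methylbutan-1-ol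
Conditions: NBS, ClTi(OiPr)3, chiral tridentate Schiff-base ligand (20 mol %, the enantiomer that gives the 2R product), hexanes, −20 °C
Reagents that add atoms: N-bromosuccinimide O=C1CCC(=O)N1Br; chlorotitanium triisopropoxide CC(C)O[Ti](Cl)(OC(C)C)OC(C)C
Why: Catalytic enantioselective bromochlorination of an allylic alcohol: the titanium-bound alkene takes Br+ from NBS and chloride is delivered anti to the more substituted carbon (Markovnikov), so the ligand enantiomer fixes the C–Br centre (future C4) as R.

Step 2
Reactants: 2 (2R)-2-bromo-3-chloro-3-methylbutan-1-ol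
Product: 3 (2R)-2-bromo-3-chloro-3-methylbutyl trifluoromethanesulfonate
Conditions: Tf2O, 2,6-lutidine, CH2Cl2, −78 °C, used at once
Reagents that add atoms: trifluoromethanesulfonic anhydride O=S(=O)(OS(=O)(=O)C(F)(F)F)C(F)(F)F
Why: O-Triflation of the primary alcohol with a hindered base at −78 °C should be clean and leaves the stereocentre untouched, the triflate being used immediately because of its reactivity.

Step 3
Reactants: 4 allyl acetoacetate (prop-2-en-1-yl 3-oxobutanoate); 3 (2R)-2-bromo-3-chloro-3-methylbutyl trifluoromethanesulfonate
Product: 5 allyl (6R)-6-bromo-7-chloro-7-methyl-3-oxooctanoate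
Conditions: 4, LiN(iPr)2 (2.1 equiv), THF, −78 → 0 °C; then 3, −78 °C
Reagents that add atoms: none
Why: γ-Alkylation of the acetoacetate dianion (SN2 at the primary triflate): the more basic terminal carbanion reacts first at −78 °C, which should outrun elimination, and the C–Br centre is not involved.

Step 4
Reactants: 5 allyl (6R)-6-bromo-7-chloro-7-methyl-3-oxooctanoate
Product: 6 allyl (3R)-3-bromo-2,2-dimethyl-6-oxocyclohexane-1-carboxylate
Conditions: (CF3)2CHOH (HFIP), rt
Reagents that add atoms: none
Why: Solvolytic bromonium-type cation–olefin cyclization: HFIP ionises the tertiary chloride with anchimeric assistance of the neighbouring bromine and the enol carbon of the β-keto ester opens the bridged ion at the tertiary carbon anti to bromine through a chair (six-membered ring, bromine equatorial), so the C–Br centre keeps its configuration while the ester-bearing carbon stays epimerisable.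

Step 5
Reactants: 6 allyl (3R)-3-bromo-2,2-dimethyl-6-oxocyclohexane-1-carboxylate; 7 acrolein (prop-2-enal)
Product: 8 allyl (3R)-3-bromo-2,2-dimethyl-6-oxo-1-(3-oxopropyl)cyclohexane-1-carboxylate
Conditions: Yb(OTf)3 (10 mol %), THF–H2O, rt
Reagents that add atoms: none
Why: Lewis-acid-catalysed Michael addition: the only acidic C–H is the one between the two carbonyls (future C6), so C11–C9 are attached regiospecifically, and the absence of base should avoid 1,3-elimination of HBr; the new quaternary centre is destroyed in step 10.

Step 6
Reactants: 8 allyl (3R)-3-bromo-2,2-dimethyl-6-oxo-1-(3-oxopropyl)cyclohexane-1-carboxylate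
Product: 9 allyl (3R)-3-bromo-1-[(2R)-2-chloro-3-oxopropyl]-2,2-dimethyl-6-oxocyclohexane-1-carboxylate
Conditions: NCS, 2,5-diphenylpyrrolidine (10 mol %, the C2-symmetric enantiomer that gives the 2R chloride), CH2Cl2, 0 °C → rt, used crude
Reagents that add atoms: N-chlorosuccinimide O=C1CCC(=O)N1Cl
Why: Enamine-catalysed asymmetric α-chlorination of an aldehyde: the chiral amine shields one enamine face toward NCS, which should set the C–Cl centre (future C10) as R under catalyst control, while the ketone and the fully substituted β-keto ester carbon cannot be chlorinated.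

Step 7
Reactants: 9 allyl (3R)-3-bromo-1-[(2R)-2-chloro-3-oxopropyl]-2,2-dimethyl-6-oxocyclohexane-1-carboxylate
Product: 10 allyl (3R)-3-bromo-1-[(2R)-2-chloro-3-hydroxybutyl]-2,2-dimethyl-6-oxocyclohexane-1-carboxylate
Conditions: MeMgBr (1.1 equiv), THF, −78 °C, cold aqueous quench
Reagents that add atoms: methylmagnesium bromide C[Mg]Br
Why: Chemoselective Grignard addition to the highly electrophilic α-chloro aldehyde at −78 °C (the neopentyl ketone and ester should not react); the new carbinol centre is removed by oxidation in step 8.

Step 8
Reactants: 10 allyl (3R)-3-bromo-1-[(2R)-2-chloro-3-hydroxybutyl]-2,2-dimethyl-6-oxocyclohexane-1-carboxylate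
Product: 11 allyl (3R)-3-bromo-1-[(2R)-2-chloro-3-oxobutyl]-2,2-dimethyl-6-oxocyclohexane-1-carboxylate
Conditions: Dess–Martin periodinane, pyridine, CH2Cl2, 0 °C → rt
Reagents that add atoms: none
Why: Dess–Martin oxidation of the secondary alcohol under buffered, non-enolising conditions should give the α-chloro methyl ketone without epimerisation of the C–Cl centre.

Step 9
Reactants: 11 allyl (3R)-3-bromo-1-[(2R)-2-chloro-3-oxobutyl]-2,2-dimethyl-6-oxocyclohexane-1-carboxylate
Product: 12 allyl (3R)-3-bromo-1-[(2R)-2-chloro-3-hydroxy-3-methylpent-4-en-1-yl]-2,2-dimethyl-6-oxocyclohexane-1-carboxylate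
Conditions: CH2=CHMgBr (1.2 equiv), THF, −78 °C, cold aqueous quench
Reagents that add atoms: vinylmagnesium bromide C=C[Mg]Br
Why: Grignard 1,2-addition to the activated α-chloro ketone, expected to follow the Cornforth/Felkin–Anh model (3S carbinol preferred); the cold quench avoids epoxide closure and the carbinol configuration is erased in step 11.

Step 10
Reactants: 12 allyl (3R)-3-bromo-1-[(2R)-2-chloro-3-hydroxy-3-methylpent-4-en-1-yl]-2,2-dimethyl-6-oxocyclohexane-1-carboxylate
Product: 14 (4R)-4-bromo-2-[(2R)-2-chloro-3-hydroxy-3-methylpent-4-en-1-yl]-3,3-dimethylcyclohexan-1-one, via β-keto acid 13 (not isolated)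
Conditions: Pd(OAc)2 (5 mol %), PPh3 (20 mol %), HCO2H, Et3N, THF, rt
Reagents that add atoms: none
Why: Palladium-catalysed deallylation–decarboxylation: zerovalent palladium ionises the allyl ester, formate reduces the π-allyl fragment to propene, and the β-keto acid loses CO2 at room temperature under neutral conditions that should spare the chlorohydrin and the bromide; the resulting α-C–H centre (C6) is an inconsequential epimer mixture.

Step 11
Reactants: 14 (4R)-4-bromo-2-[(2R)-2-chloro-3-hydroxy-3-methylpent-4-en-1-yl]-3,3-dimethylcyclohexan-1-one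
Product: 15 (4R,6R,10R)-4-bromo-10-chloro-5,5,9-trimethylspiro[5.5]undec-8-en-1-one
Conditions: TfOH (10 mol %), CH2Cl2–HFIP (4:1), −20 → 0 °C
Reagents that add atoms: none
Why: Acid converts the tertiary allylic alcohol (either C9 epimer) into the C7–C8–C9 allyl cation while the ring-A ketone enolises toward C6 (either C6 epimer), the enol carbon C6 attacks the cation terminus C7 and loss of the O–H proton restores the C1 ketone. The closest known reaction type is the acid-mediated cation–olefin (SN1′) cyclization of an allylic cation onto an enol terminator, the carbocyclic counterpart of the neryl-to-terpinyl closure. Ring B closes in a 6-(enolexo)-endo mode, with the enol double bond outside the new ring and the allyl unit inside it as the C8=C9 alkene, attack at C9 (four-membered ring) or by the C2 enol (bridged eight-membered ring) being excluded by ring size. The new stereocentre C6 is set by two elements that point the same way: C7 adds axially to the ring-A enol on the face trans to the equatorial C4 bromine and anti to the axial C5 methyl, and in the ring-B half-chair the C10 chlorine lies pseudoaxial (aligned with the cation and free of A(1,2) strain with the C9 methyl), so that the flat C1 rather than the bulky C5 takes the axial position syn to chlorine. The step needs C- over O-alkylation and a cation that is captured before it loses a proton at C10; the cyclic enol ether from O-attack can re-ionise to the same cation, the less substituted enol cannot cyclise (Curtin–Hammett funnel), and the cold, non-nucleophilic medium keeps the cation short-lived.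

Step 12
Reactants: 15 (4R,6R,10R)-4-bromo-10-chloro-5,5,9-trimethylspiro[5.5]undec-8-en-1-one
Product: 16 (4R,6R,9R,10R)-4,9-dibromo-10-chloro-5,5,9-trimethylspiro[5.5]undecan-1-one
Conditions: HBr (1 M in AcOH, 1.5 equiv), CH2Cl2, −40 → 0 °C
Reagents that add atoms: hydrogen bromide Br
Why: Ionic Markovnikov hydrobromination: protonation at C8 gives the tertiary C9 cation, which the axial C10 chlorine bridges on its own face, so bromide should enter anti and axially and the C9 centre is set as R with bromine trans to chlorine.

Step 13
Reactants: 16 (4R,6R,9R,10R)-4,9-dibromo-10-chloro-5,5,9-trimethylspiro[5.5]undecan-1-one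
Product: 17 (4R,6S,9R,10R)-4,9-dibromo-10-chloro-5,5,9-trimethyl-1-methylidenespiro[5.5]undecane
Conditions: Cp2Ti(μ-CH2)(μ-Cl)AlMe2 (Tebbe reagent), pyridine (cat.), THF–toluene, −40 → 0 °C
Reagents that add atoms: Tebbe reagent (titanocene methylidene–dimethylaluminium chloride adduct) C=[Ti](C1C=CC=C1)C1C=CC=C1.C[Al](C)Cl
Why: Tebbe methylenation: the non-basic titanium methylidene should convert the hindered α-quaternary ketone into the C1 methylidene through an oxatitanacyclobutane without enolisation, elimination or attack on the three C–halogen bonds.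

**Compound list**

1 | 3-methylbut-2-en-1-ol | CC(C)=CCO | starting material
2 | (2R)-2-bromo-3-chloro-3-methylbutan-1-ol | OC[C@@H](Br)C(C)(C)Cl | intermediate
3 | (2R)-2-bromo-3-chloro-3-methylbutyl trifluoromethanesulfonate | FC(F)(F)S(=O)(=O)OC[C@@H](Br)C(C)(C)Cl | intermediate
4 | allyl acetoacetate (prop-2-en-1-yl 3-oxobutanoate) | CC(=O)CC(=O)OCC=C | starting material
5 | allyl (6R)-6-bromo-7-chloro-7-methyl-3-oxooctanoate | C=CCOC(=O)CC(=O)CC[C@@H](Br)C(C)(C)Cl | intermediate
6 | allyl (3R)-3-bromo-2,2-dimethyl-6-oxocyclohexane-1-carboxylate (C1 epimerisable) | C=CCOC(=O)C1C(=O)CC[C@@H](Br)C1(C)C | intermediate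
7 | acrolein (prop-2-enal) | C=CC=O | starting material
8 | allyl (3R)-3-bromo-2,2-dimethyl-6-oxo-1-(3-oxopropyl)cyclohexane-1-carboxylate (C1 epimers) | C=CCOC(=O)C1(CCC=O)C(=O)CC[C@@H](Br)C1(C)C | intermediate
9 | allyl (3R)-3-bromo-1-[(2R)-2-chloro-3-oxopropyl]-2,2-dimethyl-6-oxocyclohexane-1-carboxylate (C1 epimers) | C=CCOC(=O)C1(C[C@@H](Cl)C=O)C(=O)CC[C@@H](Br)C1(C)C | intermediate
10 | allyl (3R)-3-bromo-1-[(2R)-2-chloro-3-hydroxybutyl]-2,2-dimethyl-6-oxocyclohexane-1-carboxylate (C1 and carbinol epimers) | C=CCOC(=O)C1(C[C@@H](Cl)C(C)O)C(=O)CC[C@@H](Br)C1(C)C | intermediate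
11 | allyl (3R)-3-bromo-1-[(2R)-2-chloro-3-oxobutyl]-2,2-dimethyl-6-oxocyclohexane-1-carboxylate (C1 epimers) | C=CCOC(=O)C1(C[C@@H](Cl)C(C)=O)C(=O)CC[C@@H](Br)C1(C)C | intermediate
12 | allyl (3R)-3-bromo-1-[(2R)-2-chloro-3-hydroxy-3-methylpent-4-en-1-yl]-2,2-dimethyl-6-oxocyclohexane-1-carboxylate (C1 and carbinol epimers, 3S carbinol expected to predominate) | C=CCOC(=O)C1(C[C@@H](Cl)C(C)(O)C=C)C(=O)CC[C@@H](Br)C1(C)C | intermediate
13 | (3R)-3-bromo-1-[(2R)-2-chloro-3-hydroxy-3-methylpent-4-en-1-yl]-2,2-dimethyl-6-oxocyclohexane-1-carboxylic acid (β-keto acid, not isolated) | OC(=O)C1(C[C@@H](Cl)C(C)(O)C=C)C(=O)CC[C@@H](Br)C1(C)C | intermediate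
14 | (4R)-4-bromo-2-[(2R)-2-chloro-3-hydroxy-3-methylpent-4-en-1-yl]-3,3-dimethylcyclohexan-1-one (C2 and carbinol epimers) | C=CC(C)(O)[C@H](Cl)CC1C(=O)CC[C@@H](Br)C1(C)C | intermediate
15 | (4R,6R,10R)-4-bromo-10-chloro-5,5,9-trimethylspiro[5.5]undec-8-en-1-one | O=C1CC[C@@H](Br)C(C)(C)[C@]12CC=C(C)[C@H](Cl)C2 | intermediate
16 | (4R,6R,9R,10R)-4,9-dibromo-10-chloro-5,5,9-trimethylspiro[5.5]undecan-1-one | O=C1CC[C@@H](Br)C(C)(C)[C@]12CC[C@@](C)(Br)[C@H](Cl)C2 | intermediate
17 | (4R,6S,9R,10R)-4,9-dibromo-10-chloro-5,5,9-trimethyl-1-methylidenespiro[5.5]undecane | C=C1CC[C@@H](Br)C(C)(C)[C@]12CC[C@@](C)(Br)[C@H](Cl)C2 | target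

**Count and risks**

Total step count: 13. Longest linear sequence: 13 steps (from 1).

The three steps most likely to fail:

Step 11 (key step). The allyl cation may lose a proton (diene formation, which also erodes the C10 configuration) or be captured at oxygen faster than the ring-A ketone enolises, and the facial preference at C6 may turn out lower than argued. The fallback replaces the cationic closure by a sigmatropic one. It sets out from 14, using its 3S carbinol epimer (the expected major product of step 9, separated by chromatography). Cyclodehydration of this δ-hydroxy ketone (PPTS, benzene, 4 Å molecular sieves, 60 °C) should give the cyclic allyl vinyl ether (2S,3R,6R)-6-bromo-3-chloro-2-ethenyl-2,5,5-trimethyl-3,4,5,6,7,8-hexahydro-2H-chromene F1. Heating (xylene, 140 °C, trace Et3N) should then bring about a Claisen rearrangement through the ring-enforced boat transition state; it forms the same C6–C7 bond on the ring face that carries the vinyl group, transfers the C9 configuration to C6 without any cation, and comes back to the route at 15.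

Step 12. HBr may ionise or transpose the allylic C10 chloride, and bromide may be captured on the chlorine face, which would lose the trans relationship. The fallback is a radical instead of an ionic hydrobromination. It sets out from 15: Mukaiyama-type hydrogen-atom-transfer hydrobromination (Co(acac)2 cat., PhSiH3, TsBr, t-BuOOH cat., i-PrOH–CH2Cl2, 0 °C) should place the hydrogen atom on C8 and let the tertiary C9 radical take bromine from TsBr on the face anti to the axial chlorine. It comes back to the route at 16; no new compound is formed on this way (F0).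

Step 4. The bridged cation may be captured by the ketone oxygen (O-cyclization) or may lose a proton instead of forming the C5–C6 bond. The fallback uses a silyl enol ether as the terminating group. It sets out from 5: silylation (TBSOTf, Et3N, CH2Cl2, 0 °C) should give allyl (2Z,6R)-6-bromo-3-[(tert-butyldimethylsilyl)oxy]-7-chloro-7-methyloct-2-enoate F2, in which the carbonyl oxygen is masked and the α-carbon is the only nucleophilic site. The same ionisation in HFIP should then close ring A at carbon with loss of the silyl group, coming back to the route at 6.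

Further compounds
F1 | step 11 | (2S,3R,6R)-6-bromo-3-chloro-2-ethenyl-2,5,5-trimethyl-3,4,5,6,7,8-hexahydro-2H-chromene | C=C[C@]1(C)OC2=C(C[C@H]1Cl)C(C)(C)[C@H](Br)CC2
F0 | step 12 | none | none
F2 | step 4 | allyl (2Z,6R)-6-bromo-3-[(tert-butyldimethylsilyl)oxy]-7-chloro-7-methyloct-2-enoate | C=CCOC(=O)/C=C(/CC[C@@H](Br)C(C)(C)Cl)O[Si](C)(C)C(C)(C)C
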